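**Retrosynthetic overview**
1. The target comes from its 4-O-methyl ether; the last step is a thiolate demethylation of the tetronate.
2. Key disconnection: chain C9'H2–C4 of the central furan, a ring that neither partner contains. A conjugated triene tetronate (terminal vinyl C8'=C9', converted in the flask into its primary 9-BBN borane) is joined to the β-alkyne carbon of the acyclic ynone 3-furyl-CH2-CO-C≡C-CH2OTBS. Acid then closes the furan in the same flask.
3. Enabling feature: in the central furan the chain-bearing C4 stands 1,3 to the oxygen-bearing C2 (furylmethyl) and next to an unsubstituted C5–H. Opened at O1–C2, the ring is a (Z)-4-hydroxy-2-en-1-one with C4 as its β-carbon, which is the syn-hydroalkylation product of a γ-oxy ynone. The C8'H2–C9'H2 link ending at the C4'=C5'/C6'=C7' diene is the hydroboration retron of a terminal vinyl group.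
4. The triene tetronate comes from an (S)-trienal and 4-methoxy-3-methylfuran-2(5H)-one (aldol, E1cB, Z). The trienal comes from a Negishi coupling of the chiral-pool reagent BrZnCH2CH(CH3)CO2Me with an (E,E)-trienyl iodide (acrolein, Wittig, Takai).
5. Ring order: the 3-furyl ring and the butenolide ring are bought. The central furan is the only ring made, and it is made last, in the key step.

Key step: step 10

Remark: chain atoms are numbered C1'–C9' from the ylidene carbon and the central furan O1, C2 (furylmethyl), C3, C4 (chain), C5; the tetronic acid is handled as the 4-hydroxy-2(5H)-furanone tautomer drawn.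

**Step 1**
Reactants: 1 acrolein; 2 2-(triphenyl-λ5-phosphanylidene)propanal
Product: 3 (2E)-2-methylpenta-2,4-dienal
Conditions: CH2Cl2, reflux, trace hydroquinone; careful distillation
Reagents that add atoms: none
Why: Wittig olefination with a stabilised formyl ylide should give the (E)-trisubstituted enal (vinyl trans to CHO), and the α-branched conjugated product aldehyde is much less electrophilic than acrolein, so a second olefination should stay slow.

**Step 2**
Reactants: 3 (2E)-2-methylpenta-2,4-dienal
Product: 4 (1E,3E)-1-iodo-3-methylhexa-1,3,5-triene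
Conditions: CrCl2, CHI3, THF/1,4-dioxane, 0 °C to rt, dark
Reagents that add atoms: iodoform, IC(I)I
Why: Takai olefination, in which the gem-dichromium species from CHI3 and CrCl2 adds to the aldehyde and eliminates to the (E)-alkenyl iodide, an aldehyde-selective reaction that leaves the diene alone.

**Step 3**
Reactants: 4 (1E,3E)-1-iodo-3-methylhexa-1,3,5-triene; 5 (R)-(3-methoxy-2-methyl-3-oxopropyl)zinc bromide (commercial THF solution)
Product: 6 methyl (2S,4E,6E)-2,6-dimethylnona-4,6,8-trienoate
Conditions: Pd(PPh3)4 (5 mol %), THF, rt, dark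
Reagents that add atoms: none
Why: Negishi sp3–sp2 cross-coupling keeps the geometry of the alkenyl iodide, and the stereocentre arrives ready-made with 5 and is not disturbed under these neutral conditions (the descriptor changes from R to S only because CH2Zn outranks CO2Me whereas CH2C does not).

**Step 4**
Reactants: 6 methyl (2S,4E,6E)-2,6-dimethylnona-4,6,8-trienoate
Product: 7 (2S,4E,6E)-2,6-dimethylnona-4,6,8-trienal
Conditions: DIBAL-H (1.05 equiv), CH2Cl2, −78 °C; aq Rochelle salt
Reagents that add atoms: none
Why: In this partial DIBAL-H reduction of an ester the tetrahedral aluminium hemiacetal survives at −78 °C and releases the aldehyde only on work-up, so the α-stereocentre meets no base.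

**Step 5**
Reactants: 8 4-hydroxy-3-methylfuran-2(5H)-one (3-methyltetronic acid)
Product: 9 4-methoxy-3-methylfuran-2(5H)-one
Conditions: Me2SO4, K2CO3, acetone, reflux
Reagents that add atoms: dimethyl sulfate, COS(=O)(=O)OC
Why: O-alkylation of a vinylogous carboxylic acid with a hard methylating agent should take place at the C4 oxygen of the delocalised tetronate anion.

**Step 6**
Reactants: 9 4-methoxy-3-methylfuran-2(5H)-one; 7 (2S,4E,6E)-2,6-dimethylnona-4,6,8-trienal
Product: 11 5-[(2S,4E,6E)-1-hydroxy-2,6-dimethylnona-4,6,8-trien-1-yl]-4-methoxy-3-methylfuran-2(5H)-one (diastereomer mixture at C5 and C1'), via C5-lithiated tetronate 10 (not isolated)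
Conditions: LDA, THF, −78 °C; then 7, −78 °C; aq NH4Cl
Reagents that add atoms: lithium diisopropylamide, [Li]N(C(C)C)C(C)C (its lithium stays only in 10)
Why: Vinylogous (γ) deprotonation of the methyl tetronate at C5 is followed by aldol addition of the lithium dienolate; the two new stereocentres (C5, C1') form as a mixture that does not matter because step 7 erases both, and C2' is kept because the weakly basic dienolate adds faster than it enolises the aldehyde.

**Step 7**
Reactants: 11 aldol adduct
Product: 13 (5Z)-5-[(2S,4E,6E)-2,6-dimethylnona-4,6,8-trien-1-ylidene]-4-methoxy-3-methylfuran-2(5H)-one, via C1' mesylate 12 (not isolated)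
Conditions: MsCl, Et3N, CH2Cl2, 0 °C; then DBU, 0 °C to rt
Reagents that add atoms: methanesulfonyl chloride, CS(=O)(=O)Cl (its CH3SO2 group stays only in 12)
Why: Mesylation followed by E1cB elimination through the C5 dienolate should favour the (Z)-ylidene tetronate, because the chain then lies on the side of the ring oxygen and avoids A(1,3) strain with the 4-methoxy group.

**Step 8**
Reactants: 14 2-(furan-3-yl)acetic acid
Product: 16 2-(furan-3-yl)-N-methoxy-N-methylacetamide, via acyl imidazole 15 (not isolated)
Conditions: CDI, CH2Cl2, rt; then MeNH(OMe)·HCl, rt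
Reagents that add atoms: 1,1'-carbonyldiimidazole, O=C(n1ccnc1)n1ccnc1 (its imidazole stays only in 15); N,O-dimethylhydroxylamine hydrochloride, CNOC.Cl
Why: Carboxyl activation with CDI and aminolysis of the acyl imidazole (Weinreb amide formation) run under near-neutral conditions that the furan tolerates.

**Step 9**
Reactants: 17 tert-butyldimethyl(prop-2-yn-1-yloxy)silane; 16 2-(furan-3-yl)-N-methoxy-N-methylacetamide
Product: 19 5-[(tert-butyldimethylsilyl)oxy]-1-(furan-3-yl)pent-3-yn-2-one, via lithium acetylide 18 (not isolated)
Conditions: n-BuLi, THF, −78 °C; then 16, −78 to −20 °C; inverse quench into cold aq NH4Cl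
Reagents that add atoms: n-butyllithium, [Li]CCCC (its lithium stays only in 18)
Why: In the Weinreb ketone synthesis the acetylide adds once to give a chelated tetrahedral intermediate that collapses to the ynone only on the cold quench, which prevents over-addition.

**Step 10**
Reactants: 13 triene tetronate; 19 γ-silyloxy ynone
Product: 22 (5Z)-5-{(2S,4E,6E)-9-[5-(furan-3-ylmethyl)furan-3-yl]-2,6-dimethylnona-4,6-dien-1-ylidene}-4-methoxy-3-methylfuran-2(5H)-one, via B-alkyl-9-BBN 20 (not isolated), via (Z)-silyloxy enone 21 (not isolated)
Conditions: 9-BBN-H dimer, THF, 0 °C to rt; then 19, CuOAc (10 mol %), P(OPh)3 (20 mol %), t-BuOK (10 mol %), t-BuOH (1.2 equiv), 1,4-dioxane, 40 °C; then 1 M aq HCl, THF, rt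
Reagents that add atoms: 9-borabicyclo[3.3.1]nonane, B1C2CCCC1CCC2 (its boron cage stays only in 20)
Why: Proposed new method: 9-BBN-H should add anti-Markovnikov to the only monosubstituted C=C of 13 (C8'=C9'; the 1,2-di- and trisubstituted diene bonds and the push-pull ylidene lactone are far slower), and the primary borane 20 then passes its alkyl group to copper(I) by a two-electron, tert-butoxide-assisted B-to-Cu transmetalation, which avoids a free radical at C9' that would close 3-exo onto the neighbouring diene and scramble the C6'=C7' geometry. The alkylcopper adds syn across the C≡C of 19 with carbon going to the β-carbon, as the ketone polarises the triple bond, and t-BuOH protonates the α-cuprio enone and returns CuOt-Bu, so that 21 carries C=O and CH2OTBS cis. Aqueous acid then removes the silyl group, the freed hydroxyl adds to the ketone carbon (5-exo-trig, ring closed at the O1–C2 bond) and loss of water aromatises to the 2,4-disubstituted furan, while any (E)-enone can still drain through acid-catalysed rotation of the O-protonated β,β-dialkyl enone because only the (Z)-form is removed irreversibly. The closest known reaction types are the copper(I)-catalysed syn-hydroalkylation of alkynoates with alkyl-9-BBN reagents, the copper-catalysed hydroarylation–lactonisation of γ-hydroxy alkynoates to butenolides and the hydrohalogenation–cyclodehydration of γ-hydroxy ynones to 3-halofurans; new here are the ynone acceptor and the merger with furan formation. No stereocentre is formed, and C2' and the three existing C=C geometries are remote from every bond that changes. The step needs site-selective hydroboration, β-regioselectivity and chemoselectivity for the ynone over the tetronate, secured respectively by the single terminal vinyl group, by the ketone and by the donor-deactivated (4-OMe, ring O) acceptor character of the ylidene lactone.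

**Step 11**
Reactants: 22 O-methyl ether of the target
Product: 23 (5Z)-5-{(2S,4E,6E)-9-[5-(furan-3-ylmethyl)furan-3-yl]-2,6-dimethylnona-4,6-dien-1-ylidene}-4-hydroxy-3-methylfuran-2(5H)-one (target)
Conditions: n-PrSLi (from n-PrSH and n-BuLi), HMPA/THF, rt; then 0.5 M HCl, 0 °C
Reagents that add atoms: none
Why: SN2 O-demethylation of a vinylogous methyl ester by a soft thiolate in a dipolar aprotic medium is driven by the stabilised tetronate leaving group and should leave the furans, the diene, the ylidene geometry and C2' untouched.

**Compound list**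
1 | acrolein | C=CC=O | starting material
2 | 2-(triphenyl-λ5-phosphanylidene)propanal | CC(C=O)=P(c1ccccc1)(c1ccccc1)c1ccccc1 | starting material
3 | (2E)-2-methylpenta-2,4-dienal | O=C/C(C)=C/C=C | intermediate
4 | (1E,3E)-1-iodo-3-methylhexa-1,3,5-triene | I/C=C/C(C)=C/C=C | intermediate
5 | (R)-(3-methoxy-2-methyl-3-oxopropyl)zinc bromide | COC(=O)[C@@H](C)C[Zn]Br | starting material
6 | methyl (2S,4E,6E)-2,6-dimethylnona-4,6,8-trienoate | COC(=O)[C@@H](C)C/C=C/C(C)=C/C=C | intermediate
7 | (2S,4E,6E)-2,6-dimethylnona-4,6,8-trienal | O=C[C@@H](C)C/C=C/C(C)=C/C=C | intermediate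
8 | 4-hydroxy-3-methylfuran-2(5H)-one | CC1=C(O)COC1=O | starting material
9 | 4-methoxy-3-methylfuran-2(5H)-one | COC1=C(C)C(=O)OC1 | intermediate
10 | 5-lithio-4-methoxy-3-methylfuran-2(5H)-one (lithium dienolate) | [Li]C1OC(=O)C(C)=C1OC | intermediate
11 | 5-[(2S,4E,6E)-1-hydroxy-2,6-dimethylnona-4,6,8-trien-1-yl]-4-methoxy-3-methylfuran-2(5H)-one | COC1=C(C)C(=O)OC1C(O)[C@@H](C)C/C=C/C(C)=C/C=C | intermediate
12 | C1' methanesulfonate of 11 | COC1=C(C)C(=O)OC1C(OS(C)(=O)=O)[C@@H](C)C/C=C/C(C)=C/C=C | intermediate
13 | (5Z)-5-[(2S,4E,6E)-2,6-dimethylnona-4,6,8-trien-1-ylidene]-4-methoxy-3-methylfuran-2(5H)-one | COC1=C(C)C(=O)O/C1=C\[C@@H](C)C/C=C/C(C)=C/C=C | intermediate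
14 | 2-(furan-3-yl)acetic acid | OC(=O)Cc1ccoc1 | starting material
15 | 2-(furan-3-yl)-1-(1H-imidazol-1-yl)ethan-1-one | O=C(Cc1ccoc1)n1ccnc1 | intermediate
16 | 2-(furan-3-yl)-N-methoxy-N-methylacetamide | CON(C)C(=O)Cc1ccoc1 | intermediate
17 | tert-butyldimethyl(prop-2-yn-1-yloxy)silane | C#CCO[Si](C)(C)C(C)(C)C | starting material
18 | lithium acetylide of 17 | [Li]C#CCO[Si](C)(C)C(C)(C)C | intermediate
19 | 5-[(tert-butyldimethylsilyl)oxy]-1-(furan-3-yl)pent-3-yn-2-one | O=C(Cc1ccoc1)C#CCO[Si](C)(C)C(C)(C)C | intermediate
20 | (5Z)-5-[(2S,4E,6E)-9-(9-borabicyclo[3.3.1]nonan-9-yl)-2,6-dimethylnona-4,6-dien-1-ylidene]-4-methoxy-3-methylfuran-2(5H)-one | COC1=C(C)C(=O)O/C1=C\[C@@H](C)C/C=C/C(C)=C/CCB1C2CCCC1CCC2 | intermediate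
21 | (5Z)-5-[(2S,4E,6E,10Z)-10-{[(tert-butyldimethylsilyl)oxy]methyl}-13-(furan-3-yl)-2,6-dimethyl-12-oxotrideca-4,6,10-trien-1-ylidene]-4-methoxy-3-methylfuran-2(5H)-one | COC1=C(C)C(=O)O/C1=C\[C@@H](C)C/C=C/C(C)=C/CC/C(CO[Si](C)(C)C(C)(C)C)=C/C(=O)Cc1ccoc1 | intermediate
22 | (5Z)-5-{(2S,4E,6E)-9-[5-(furan-3-ylmethyl)furan-3-yl]-2,6-dimethylnona-4,6-dien-1-ylidene}-4-methoxy-3-methylfuran-2(5H)-one | COC1=C(C)C(=O)O/C1=C\[C@@H](C)C/C=C/C(C)=C/CCc1coc(Cc2ccoc2)c1 | intermediate
23 | (5Z)-5-{(2S,4E,6E)-9-[5-(furan-3-ylmethyl)furan-3-yl]-2,6-dimethylnona-4,6-dien-1-ylidene}-4-hydroxy-3-methylfuran-2(5H)-one | CC1=C(O)/C(=C/[C@@H](C)C/C=C/C(C)=C/CCc2coc(Cc3ccoc3)c2)OC1=O | target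

**Step count**
Total step count: 11. Longest linear sequence: 8 steps (1, 2, 3, 4, 6, 7, 10, 11).

**Steps most likely to fail**

**Step 10 (proposed new method).**
- What may go wrong:
  - Boron-to-copper transfer may be slow.
  - The catalytic base may enolise or isomerise the ynone before carbocupration.
  - Hydroboration may spill over into the internal diene.
  - The enone may stall in the geometry that cannot cyclise.
- Fallback, by known chemistry, sets out from 19 and 13 and returns at 22. Treatment of 19 with 48 % aq HBr in toluene (0 °C to rt) should cleave the silyl ether, add HBr to the ynone and cyclodehydrate to 4-bromo-2-(furan-3-ylmethyl)furan F1. This is the established hydrohalogenation–cyclodehydration of γ-hydroxy ynones.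
- The borane 20 is made from 13 as in step 10. It is then joined to F1 by a B-alkyl Suzuki–Miyaura coupling (PdCl2(dppf), aq K3PO4, DMF/THF, 50 °C) to give 22.

**Step 7.**
- What may go wrong: the E1cB elimination may run with incomplete Z selectivity, and long contact with DBU may epimerise the allylic C2' centre by vinylogous deprotonation.
- Fallback sets out from 9 and 7 and returns at 13. Radical bromination of 9 at the doubly activated C5–H (NBS, AIBN, PhCF3, reflux) should give 5-bromo-4-methoxy-3-methylfuran-2(5H)-one F2.
- A Michaelis–Arbuzov reaction with P(OEt)3 should then give diethyl (3-methoxy-4-methyl-5-oxo-2,5-dihydrofuran-2-yl)phosphonate F3.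
- A Horner–Wadsworth–Emmons olefination of 7 under LiCl/DBU (Masamune–Roush) conditions forms C5=C1' directly, without a carbinol or sulfonate stage.

**Step 2.**
- What may go wrong: E selectivity may erode with a conjugated aldehyde, and the volatile dienal and the light-sensitive trienyl iodide may be lost during the chromium work-up.
- Fallback sets out from 3 and returns at 4. Corey–Fuchs homologation (CBr4, PPh3, CH2Cl2, 0 °C) should give (3E)-1,1-dibromo-3-methylhexa-1,3,5-triene F4.
- n-BuLi (THF, −78 °C, then water) should give (3E)-3-methylhexa-3,5-dien-1-yne F5.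
- Syn-hydrozirconation of the terminal alkyne with Cp2Zr(H)Cl followed by I2 fixes the E geometry by the mode of addition and gives 4.

**Further compounds**
F1 | step 10 | 4-bromo-2-(furan-3-ylmethyl)furan | Brc1coc(Cc2ccoc2)c1
F2 | step 7 | 5-bromo-4-methoxy-3-methylfuran-2(5H)-one | COC1=C(C)C(=O)OC1Br
F3 | step 7 | diethyl (3-methoxy-4-methyl-5-oxo-2,5-dihydrofuran-2-yl)phosphonate | CCOP(=O)(OCC)C1OC(=O)C(C)=C1OC
F4 | step 2 | (3E)-1,1-dibromo-3-methylhexa-1,3,5-triene | BrC(Br)=C/C(C)=C/C=C
F5 | step 2 | (3E)-3-methylhexa-3,5-dien-1-yne | C#C/C(C)=C/C=C
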